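**Retrosynthetic overview**
1. Target 15 ⇐ 3,3′-diketone 14 ⇐ 3β,3′β-diol 13; both axial carbinols are set last by a bulky hydride.
2. Central C-11–C-11′ bond: visible-light chromium/photoredox radical hydroalkylation of diene 8 (unsaturated half) with iodide 12 (saturated half), which also sets C-9.
3. Iodide 12 ⇐ diene 8 by hydroboration (C-9′) and HAT hydrogenation (C-8′), so both halves come from one bicyclic diene.
4. Diene 8 ⇐ enone 7 (Wittig); ring A is closed onto the carvone ring (ring B) by HAT radical cyclisation of the isopropenyl group onto an aldehyde (C-3–C-4 bond).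
5. (R)-Carvone supplies C-5; α′-methylation then propargylation sets C-10. Ring order: ring B bought, ring A formed, then the two bicycles joined.

Assumption: each decalin half is numbered as a drimane (C-3 carbinol, C-4 gem-dimethyl, C-8 methyl-bearing carbon, C-11 the CH2 on C-9, primed locants for the saturated half, β = face of the C-10 methyl); the target SMILES is read as the 3α,3′α-diol with 5α-H, 9α-H and 10β-Me in both halves and 8′β-H (8′α-methyl).

**Step 1**
Reactants: 1 (R)-(−)-carvone
Product: 3 (5R,6S)-2,6-dimethyl-5-(prop-1-en-2-yl)cyclohex-2-en-1-one (trans-6-methylcarvone), via lithium dienolate 2 (not isolated)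
Conditions: LiN(iPr)2, THF, −78 °C; MeI, −78 → 0 °C
Reagents that add atoms: iodomethane CI
Why: Kinetic α′-deprotonation gives the cross-conjugated dienolate, which is C-methylated (enolate alkylation); the new C-6 centre (mainly trans to isopropenyl) is erased again in step 2, so its ratio does not matter.

**Step 2**
Reactants: 3 (5R,6S)-2,6-dimethyl-5-(prop-1-en-2-yl)cyclohex-2-en-1-one
Product: 5 (5S,6S)-2,6-dimethyl-5-(prop-1-en-2-yl)-6-(prop-2-yn-1-yl)cyclohex-2-en-1-one, via lithium enolate 4 (not isolated)
Conditions: LiN(iPr)2, THF/DMPU, −78 °C; propargyl bromide, −78 → −20 °C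
Reagents that add atoms: 3-bromoprop-1-yne C#CCBr
Why: Diastereoselective enolate alkylation in which the electrophile enters anti to the adjacent isopropenyl group, so the propargyl chain (future C-1 to C-3) ends trans and the methyl cis to it, which is the C-10 configuration of both halves.

**Step 3**
Reactants: 5 (5S,6S)-2,6-dimethyl-5-(prop-1-en-2-yl)-6-(prop-2-yn-1-yl)cyclohex-2-en-1-one
Product: 6 3-[(1S,6S)-1,3-dimethyl-2-oxo-6-(prop-1-en-2-yl)cyclohex-3-en-1-yl]propanal
Conditions: [CpRu(MeCN)3]PF6 (2 mol%), 5,5′-bis(trifluoromethyl)-2,2′-bipyridine (2 mol%), NMP/H2O 4:1, 25 °C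
Reagents that add atoms: water O
Why: Ruthenium-catalysed anti-Markovnikov hydration of the terminal alkyne through a vinylidene gives the aldehyde selectively; the enone and isopropenyl group are inert and no stereocentre is touched.

**Step 4**
Reactants: 6 3-[(1S,6S)-1,3-dimethyl-2-oxo-6-(prop-1-en-2-yl)cyclohex-3-en-1-yl]propanal
Product: 7 3β-hydroxy-11-nordrim-7-en-9-one [(4aS,6S,8aS)-6-hydroxy-2,5,5,8a-tetramethyl-4a,5,6,7,8,8a-hexahydronaphthalen-1(4H)-one]
Conditions: Fe(acac)3 (30 mol%), PhSiH3 (2.5 equiv), EtOH (0.02 M), 60 °C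
Reagents that add atoms: none
Why: Iron hydride hydrogen-atom transfer (Mukaiyama-type HAT, established for radical cyclisation of alkenes onto tethered ketones) to the isopropenyl group gives the tertiary C-4 radical, which closes ring A by 6-exo addition to the aldehyde carbon (C-3–C-4 bond and gem-dimethyl group formed), the alkoxy radical being reduced in the silane/ethanol medium; the ring fusion is necessarily trans because C-5 and C-10 are already fixed, and a chair transition state with equatorial oxygen should give mainly the 3β-alcohol (any 3α epimer converges in step 10).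

**Step 5**
Reactants: 7 3β-hydroxy-11-nordrim-7-en-9-one
Product: 8 drima-7,9(11)-dien-3β-ol
Conditions: Ph3PCH3Br (3.5 equiv), KOtBu (3.3 equiv), toluene, 90 °C
Reagents that add atoms: methyltriphenylphosphonium bromide C[P+](c1ccccc1)(c1ccccc1)c1ccccc1.[Br-]
Why: Wittig methylenation of the hindered enone carbonyl with excess ylide (the C-3 alkoxide is a spectator) gives the transoid exocyclic diene without touching a stereocentre.

**Step 6**
Reactants: 8 drima-7,9(11)-dien-3β-ol
Product: 10 drim-7-ene-3β,11-diol (3β-hydroxydrimenol), via B-(3β-hydroxydrim-7-en-11-yl)-9-BBN 9 (not isolated)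
Conditions: 9-BBN (2.5 equiv), THF, 0 → 25 °C; then NaOH, H2O2, 0 °C
Reagents that add atoms: 9-borabicyclo[3.3.1]nonane C1CC2CCCC(C1)B2 (boron present in 9 only); hydrogen peroxide OO
Why: Hydroboration–oxidation in which the bulky borane adds only to the exocyclic 1,1-disubstituted alkene, boron to C-11 and hydrogen to C-9 from the α face opposite the axial C-10 methyl, setting 9α-H with the CH2OH group β and equatorial; the trisubstituted 7-ene is left.

**Step 7**
Reactants: 10 drim-7-ene-3β,11-diol
Product: 11 8β(H)-drimane-3β,11-diol (8α-methyl; 9β-CH2OH)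
Conditions: Mn(dpm)3 (10 mol%), PhSiH3 (1.5 equiv), t-BuOOH (1.5 equiv), i-PrOH, 22 °C
Reagents that add atoms: none
Why: Radical HAT hydrogenation of the trisubstituted alkene, in which the tertiary C-8 radical takes up hydrogen axially (β face) to give the thermodynamically preferred equatorial 8α-methyl group trans to the C-9 side chain, whereas surface hydrogenation would give the axial 8β-methyl epimer.

**Step 8**
Reactants: 11 8β(H)-drimane-3β,11-diol
Product: 12 11-iodo-8β(H)-driman-3β-ol
Conditions: PPh3, I2, imidazole, CH2Cl2, 0 → 25 °C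
Reagents that add atoms: iodine II
Why: Appel iodination is selective for the primary alcohol over the secondary C-3 carbinol shielded by the gem-dimethyl group; no stereocentre is involved.

**Step 9**
Reactants: 8 drima-7,9(11)-dien-3β-ol; 12 11-iodo-8β(H)-driman-3β-ol
Product: 13 11-[3β-hydroxy-8β(H)-driman-11-yl]drim-7-en-3β-ol (the 3,3′-bis-epimer of the target)
Conditions: 8 (2.5 equiv, excess recovered), 4CzIPN (3 mol%), CrCl2 (10 mol%), Et3N (3 equiv), DMF (0.5 M in 8), 450 nm LEDs, 25 °C
Reagents that add atoms: none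
Why: Proposed new method: photoredox/chromium-catalysed reductive 1,2-hydroalkylation of a 1,3-diene with an unactivated primary alkyl iodide, in which excited 4CzIPN oxidises Et3N, the α-aminoalkyl radical abstracts iodine from 12 (halogen-atom transfer), the primary C-11′ radical adds to the unhindered exocyclic CH2 (C-11) of 8 to form the C-11–C-11′ bond and an allyl radical over C-7/C-8/C-9, this is captured at the less hindered C-7 by divalent chromium (regenerated from trivalent chromium by the reduced photocatalyst), and the allylchromium is protonated by Et3NH+ in SE2′ fashion at the γ carbon C-9 on the α face opposite the C-10 methyl to give the 7-ene and 9α-H with full cross-selectivity; the closest known reaction types are the chromium-mediated three-component coupling of alkyl halides, 1,3-dienes and aldehydes (radical addition followed by Nozaki–Hiyama–Kishi-type γ-selective allylation), its photoredox/chromium catalytic variants, and the γ-selective protonolysis of allylchromium species in chromous reductions of allylic halides.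

**Step 10**
Reactants: 13 11-[3β-hydroxy-8β(H)-driman-11-yl]drim-7-en-3β-ol
Product: 14 11-[3-oxo-8β(H)-driman-11-yl]drim-7-en-3-one (the 3,3′-diketone)
Conditions: Dess–Martin periodinane (3 equiv), NaHCO3, CH2Cl2, 0 → 25 °C
Reagents that add atoms: none
Why: Dess–Martin oxidation converts both hindered secondary carbinols to ketones under buffered conditions that leave the 7-ene and the allylic C-9 centre untouched, and it converges any 3α material from step 4.

**Step 11**
Reactants: 14 11-[3-oxo-8β(H)-driman-11-yl]drim-7-en-3-one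
Product: 15 11-[3α-hydroxy-8β(H)-driman-11-yl]drim-7-en-3α-ol (CNP0194061.3)
Conditions: LiBH(s-Bu)3 (3 equiv), THF, −78 °C; then H2O
Reagents that add atoms: none
Why: Substrate-controlled ketone reduction in which the bulky trialkylborohydride attacks each 4,4-dimethyl-3-ketone of the trans-decalin along the equatorial trajectory, giving both axial 3α-alcohols as in 3-oxotriterpenoid reductions; the alkene is inert.

**Compound list**
1 | (R)-(−)-carvone | CC1=CC[C@@H](C(C)=C)CC1=O | starting material
2 | lithium dienolate of 1 | CC1=CC[C@@H](C(C)=C)C=C1O[Li] | intermediate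
3 | (5R,6S)-2,6-dimethyl-5-(prop-1-en-2-yl)cyclohex-2-en-1-one (trans-6-methylcarvone, major epimer) | CC1=CC[C@@H](C(C)=C)[C@H](C)C1=O | intermediate
4 | lithium enolate of 3 | CC1=CC[C@@H](C(C)=C)C(C)=C1O[Li] | intermediate
5 | (5S,6S)-2,6-dimethyl-5-(prop-1-en-2-yl)-6-(prop-2-yn-1-yl)cyclohex-2-en-1-one | CC1=CC[C@@H](C(C)=C)[C@](C)(CC#C)C1=O | intermediate
6 | 3-[(1S,6S)-1,3-dimethyl-2-oxo-6-(prop-1-en-2-yl)cyclohex-3-en-1-yl]propanal | CC1=CC[C@@H](C(C)=C)[C@](C)(CCC=O)C1=O | intermediate
7 | 3β-hydroxy-11-nordrim-7-en-9-one | CC1=CC[C@H]2C(C)(C)[C@@H](O)CC[C@]2(C)C1=O | intermediate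
8 | drima-7,9(11)-dien-3β-ol | CC1=CC[C@H]2C(C)(C)[C@@H](O)CC[C@]2(C)C1=C | intermediate
9 | B-(3β-hydroxydrim-7-en-11-yl)-9-borabicyclo[3.3.1]nonane | CC1=CC[C@H]2C(C)(C)[C@@H](O)CC[C@]2(C)[C@H]1CB1C2CCCC1CCC2 | intermediate
10 | drim-7-ene-3β,11-diol | CC1=CC[C@H]2C(C)(C)[C@@H](O)CC[C@]2(C)[C@H]1CO | intermediate
11 | 8β(H)-drimane-3β,11-diol | OC[C@H]1[C@H](C)CC[C@H]2C(C)(C)[C@@H](O)CC[C@]12C | intermediate
12 | 11-iodo-8β(H)-driman-3β-ol | IC[C@H]1[C@H](C)CC[C@H]2C(C)(C)[C@@H](O)CC[C@]12C | intermediate
13 | 11-[3β-hydroxy-8β(H)-driman-11-yl]drim-7-en-3β-ol | CC1=CC[C@H]2C(C)(C)[C@@H](O)CC[C@]2(C)[C@H]1CC[C@H]1[C@H](C)CC[C@H]2C(C)(C)[C@@H](O)CC[C@]12C | intermediate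
14 | 11-[3-oxo-8β(H)-driman-11-yl]drim-7-en-3-one | CC1=CC[C@H]2C(C)(C)C(=O)CC[C@]2(C)[C@H]1CC[C@H]1[C@H](C)CC[C@H]2C(C)(C)C(=O)CC[C@]12C | intermediate
15 | 11-[3α-hydroxy-8β(H)-driman-11-yl]drim-7-en-3α-ol (CNP0194061.3) | CC1=CC[C@H]2C(C)(C)[C@H](O)CC[C@]2(C)[C@H]1CC[C@H]1[C@H](C)CC[C@H]2C(C)(C)[C@H](O)CC[C@]12C | target

**Totals**
Total step count: 11. Longest linear sequence: 11 steps (1 → 8 → 12 → 13 → 15); diene 8 serves both as the unsaturated half and as the precursor of the saturated half.

**Three steps most likely to fail**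

Step 9 (the proposed new coupling). Risks are capture or reduction of the primary radical before it adds to the diene, and protonation of the allylchromium at C-7 instead of C-9. The fallback uses known chemistry and sets out from 10 and 11. Appel bromination (CBr4, PPh3, CH2Cl2) gives 11-bromodrim-7-en-3β-ol F7 and 11-bromo-8β(H)-driman-3β-ol F8. These are joined by the known silyl-radical-mediated nickel/photoredox cross-electrophile coupling of two alkyl bromides (Ir[dF(CF3)ppy]2(dtbbpy)PF6, NiCl2(dme), 4,4′-di-tert-butyl-2,2′-bipyridine, (Me3Si)3SiOH, Na2CO3, blue LEDs, F7 in threefold excess). The cross product is separated from the homodimers on AgNO3-impregnated silica, and the route is rejoined at 13.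

Step 4 (HAT cyclisation onto the aldehyde). Risks are aldehyde or enone reduction and reversible ring closure. The fallback sets out from 6. The aldehyde is converted (I2, aqueous NH3, THF) into 3-[(1S,6S)-1,3-dimethyl-2-oxo-6-(prop-1-en-2-yl)cyclohex-3-en-1-yl]propanenitrile F1. The known Fe(acac)3/PhSiH3 HAT cyclisation onto a nitrile, where C–C bond formation is irreversible, gives the ketimine 3-imino-11-nordrim-7-en-9-one F2 (not isolated). Acidic work-up hydrolyses it to 11-nordrim-7-ene-3,9-dione F3. NaBH4 (MeOH/CH2Cl2, −78 °C) then reduces the unconjugated C-3 ketone in preference to the hindered conjugated enone, with axial hydride delivery giving the equatorial 3β-alcohol, and the route is rejoined at 7.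

Step 7 (HAT hydrogenation). Risks are formation of the axial 8β-methyl epimer or incomplete reduction. The fallback sets out from 7 and fixes C-8 by enolate equilibration instead. Hydrogenation of the enone (H2, Pd/C, EtOAc) followed by NaOMe/MeOH equilibration gives the equatorial 8α-methyl ketone 3β-hydroxy-11-nor-8β(H)-driman-9-one F4. Wittig methylenation (Ph3PCH3Br, KOtBu, toluene) gives 8β(H)-drim-9(11)-en-3β-ol F5. Hydroboration with 9-BBN from the α face gives B-[3β-hydroxy-8β(H)-driman-11-yl]-9-borabicyclo[3.3.1]nonane F6 (not isolated), and NaOH/H2O2 oxidation rejoins the route at 11.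

**Further compounds**
F1 | step 4 | 3-[(1S,6S)-1,3-dimethyl-2-oxo-6-(prop-1-en-2-yl)cyclohex-3-en-1-yl]propanenitrile | CC1=CC[C@@H](C(C)=C)[C@](C)(CCC#N)C1=O
F2 | step 4 | 3-imino-11-nordrim-7-en-9-one | CC1=CC[C@H]2C(C)(C)C(=N)CC[C@]2(C)C1=O
F3 | step 4 | 11-nordrim-7-ene-3,9-dione | CC1=CC[C@H]2C(C)(C)C(=O)CC[C@]2(C)C1=O
F4 | step 7 | 3β-hydroxy-11-nor-8β(H)-driman-9-one | C[C@@H]1CC[C@H]2C(C)(C)[C@@H](O)CC[C@]2(C)C1=O
F5 | step 7 | 8β(H)-drim-9(11)-en-3β-ol | C[C@@H]1CC[C@H]2C(C)(C)[C@@H](O)CC[C@]2(C)C1=C
F6 | step 7 | B-[3β-hydroxy-8β(H)-driman-11-yl]-9-borabicyclo[3.3.1]nonane | C[C@@H]1CC[C@H]2C(C)(C)[C@@H](O)CC[C@]2(C)[C@H]1CB1C2CCCC1CCC2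
F7 | step 9 | 11-bromodrim-7-en-3β-ol | CC1=CC[C@H]2C(C)(C)[C@@H](O)CC[C@]2(C)[C@H]1CBr
F8 | step 9 | 11-bromo-8β(H)-driman-3β-ol | BrC[C@H]1[C@H](C)CC[C@H]2C(C)(C)[C@@H](O)CC[C@]12C
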